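The decision is to follow one quantity through winter: the balance level, meaning the amount of single product at which its making, k[starting material][partner], equals a first-order loss, kL[single product]. In winter this quasi-steady-state level is expected to sink while single product climbs towards it.

the same everywhere: starting material 0.10 M
- gamma: partner 0.097 M; run made earlier
- eta: partner 0.23 M; run made earlier
- zeta: partner 0.45 M; run made earlier
- winter: partner 0.120 M; time 2.5 h
- autumn: partner 0.250 M; time 2.5 h
- summer: partner 0.400 M; time 2.5 h

| run | time / h | single product / % | double product / % | starting material / % |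
|---|---|---|---|---|
| gamma | 0.200 | 6.0 | 0 | 93.5 |
| gamma | 0.417 | 11.7 | 0.1 | 87.1 |
| gamma | 0.667 | 16.6 | 0.4 | 81.4 |
| gamma | 1.33 | 24.5 | 0.3 | 68.7 |
| gamma | 2.50 | 29.3 | 1.0 | 54.7 |
| eta | 0.200 | 13.9 | 0.1 | 85.8 |
| eta | 0.667 | 33.7 | 0.6 | 61.5 |
| eta | 1.33 | 45.7 | 0.9 | 40.8 |
| eta | 2.00 | 48.7 | 1.0 | 27.8 |
| eta | 2.50 | 46.8 | 1.4 | 21.7 |
| zeta | 0.500 | 46.6 | 0.8 | 48.7 |
| zeta | 1.00 | 60.1 | 1.6 | 24.5 |
| zeta | 1.50 | 60.7 | 1.4 | 12.9 |
| zeta | 2.00 | 55.6 | 1.6 | 7.6 |
| zeta | 2.50 | 49.3 | 1.5 | 3.9 |

(each reading ± 0.3 percentage points)

1. single product at the end, in percent of the starting material charged, for each flask in turn (winter, autumn, summer)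

- the analysis behind the earlier runs scatters by 0.3 percentage points, standard deviation

Which numbers must be known well? The scatter, 0.3 percentage points on a reading of 48.7%, moves little. Double product reads 1.4% in eta at 2.50 h, less than the 30.1% missing from the balance there, so it counts as a small drain.

Eta at 2.00 h, with [partner] at 0.158 M, gives k = 3.47 M⁻¹ h⁻¹. Winter then keeps 46.8% of its starting material at 2.5 h. Twice that k leaves 28.6%, and the larger constant acting on less material puts the making rate at 89.2% of its former value.

The level is inversely proportional to kL, so kL is the number to get right. At a peak, making equals loss, and eta's highest single-product reading stands at 2.00 h, so kL reads 0.313 h⁻¹. My reckoning puts winter's balance level at 2.5 h at 34.7%. Gamma at 2.50 h still reads 29.3%, below its level of 31.4%, so winter, with a little more partner, should stand near its crossing.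

The forecast gives 34.9%, 48.1% and 50%, calling the loss “roughly first order and rising only slightly with partner”. For winter it lies 0.20 points above my level.

The flasks give 33.7%, 48.0% and 50.2%.

    partner + double product → tris adduct (k = 7.70 M⁻¹ h⁻¹)
    partner + single product → double product (k = 0.180 M⁻¹ h⁻¹)
    starting material + partner → single product (k = 3.50 M⁻¹ h⁻¹)
    starting material → decomposition product (k = 3.80 × 10⁻⁴ h⁻¹)
    single product → decomposed reagent (k = 0.300 h⁻¹)

In winter, single product is made 3.28 times faster than it is used up at 0.839 h, each step taken net, and 1.02 times at 2.50 h, and its 33.7% stands beside the balance level of 34.7%. Autumn at 2.50 h holds 18.4% starting material and 65.1% of its partner, which scales winter's level to a balance level for autumn of 33.3%, less than the 48.0% of single product standing there.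

The numbers in the tables are calculated with made-up constants.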